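## Retrosynthetic overview

1. Ring numbering: C1 bears CH2OBz, C2 is the vinylic CH, C3 is CH-OBz, and C4, C5, C6 are the three CH-OH. Target 8 comes from anti hydrolysis at allylic C6 of the syn-epoxy alcohol 7, which comes from OH-directed epoxidation of the trans-diene 6.
2. Diene 6 comes from a Rh(I)/Josiphos anti-SN2' opening of the achiral oxanorbornadiene 5 with benzoic acid. This step makes C1=C2, places the benzoate on C3 trans to the freed C4-OH, and sets the absolute configuration by choosing one of two enantiotopic C=C arms.
3. Compound 5 comes from a Diels-Alder reaction of furfuryl benzoate 2 with (Z)-1,2-bis(phenylsulfonyl)ethene 3 as an acetylene equivalent, followed by reductive loss of both sulfonyl groups. The cycloaddition makes C1-C2 and C3-C4 together.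
4. Ring order: the furan is bought; step 2 forms the carbocycle and a temporary 1,4-oxygen bridge; step 4 cleaves the bridge; step 5 forms a temporary oxirane, which step 6 opens. No protecting groups are used.
5. Enabling feature: in the cyclohexene ring, C1 (sp2, bearing CH2OBz) and C4 (bearing a free OH) are para to each other, so the C4 oxygen can be tied back to C1. C1-C6-C5-C4-O is then the furan ring of furfuryl benzoate, and C2-C3 is a two-carbon dienophile.

Key step: step 2

Remark: the ring numbers above are kept for the bicyclic intermediates, in which the oxygen bridge spans C1 and C4.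

Assumption: the (R,S) antipode of the Josiphos ligand is taken to deliver the (3R,4R) product. The sense of induction must be verified, and the mirror-image ligand is equally available.

## Route

Step 1
Reactants: 1 furfuryl alcohol
Product: 2 furfuryl benzoate
Conditions: BzCl, Et3N, DMAP (cat.), CH2Cl2, 0 °C to rt
Reagents that add atoms: benzoyl chloride, O=C(Cl)c1ccccc1
Why: DMAP-catalysed O-acylation (nucleophilic acyl substitution) of a primary alcohol in basic medium, which spares the acid-sensitive furan; no stereocentre is formed.

Step 2
Reactants: 2 furfuryl benzoate; 3 (Z)-1,2-bis(phenylsulfonyl)ethene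
Product: 4 racemic [2,3-cis-bis(phenylsulfonyl)-7-oxabicyclo[2.2.1]hept-5-en-1-yl]methyl benzoate
Conditions: 2 (1.5 equiv), 3, CH2Cl2 (concentrated), rt to 40 °C, dark
Reagents that add atoms: none
Why: This is a concerted, suprafacial, normal-electron-demand [4π+2π] Diels-Alder cycloaddition of the two furan α-carbons to the doubly sulfonyl-activated alkene, the established use of 1,2-bis(phenylsulfonyl)ethene as an acetylene equivalent towards furans. It closes the six-membered carbocycle C1-C6 intermolecularly by making C1-C2 and C3-C4 at the same time, and it converts the furan ring into the 1,4-oxygen bridge of a 7-oxabicyclo[2.2.1]heptene, so both rings arise by cycloaddition and not by a separate cyclisation mode. The bridgeheads C1 and C4 are forced cis by suprafacial addition across the planar furan, and C2 and C3 are cis because the Z geometry is transferred stereospecifically; the adduct is racemic and its endo/exo composition is irrelevant, since in step 3 C2 and C3 become sp2 and C1 and C4 lose their stereogenicity. The usual regiochemical problem of 2-substituted furans does not arise because the dienophile is constitutionally symmetrical, and the Lewis-acid-free medium keeps the ionisable furfuryl ester intact. The only selectivity needed is thermodynamic (adduct against cycloreversion), which high concentration, low temperature and the two strongly withdrawing sulfonyl groups should secure. In one operation two flat, achiral components deliver all six ring carbons, the C4 oxygen and, stored as the strained C1-O bond, the latent C1=C2 alkene.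

Step 3
Reactants: 4 racemic bis-sulfone adduct
Product: 5 (7-oxabicyclo[2.2.1]hepta-2,5-dien-1-yl)methyl benzoate
Conditions: 6% Na(Hg), NaH2PO4, MeOH-THF, -20 to 0 °C
Reagents that add atoms: none
Why: Reductive 1,2-elimination of a vicinal bis-sulfone (Julia-type, the standard unmasking of this acetylene equivalent): electron transfer cleaves one C-S bond and the second sulfinate, a much better leaving group than the bridge alkoxide, is expelled to give C2=C3, so all stereocentres of 4 vanish and 5 is achiral with a mirror plane through C1, C4 and O.

Step 4
Reactants: 5 (7-oxabicyclo[2.2.1]hepta-2,5-dien-1-yl)methyl benzoate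
Product: 6 [(3R,4R)-3-(benzoyloxy)-4-hydroxycyclohexa-1,5-dien-1-yl]methyl benzoate
Conditions: [Rh(cod)Cl]2 (2.5 mol %), (R,S)-PPF-PtBu2 (Josiphos, 6 mol %), PhCO2H (1.5 equiv), Et3N (1 equiv), Et3N·HCl (additive), THF, rt to 40 °C
Reagents that add atoms: benzoic acid, O=C(O)c1ccccc1
Why: Proposed new method: exo-bound Rh(I) should insert with retention into the more substituted allylic bridgehead C1-O bond, and benzoate should attack the allyl-rhodium anti to the metal at the terminus remote from CH2OBz (C3), giving C1=C2 and the C3 benzoate trans to the liberated C4-OH; because 5 has a mirror plane, the ligand only has to choose between two enantiotopic C=C arms, and the arm on which catalyst preference and the substrate bias for C1-O cleavage coincide should lead to (3R,4R)-6. The closest known reaction types are the Rh(I)-catalysed alcoholysis of 7-oxanorbornadienes to 5,6-disubstituted cyclohexa-1,3-dienes, the Rh/Josiphos asymmetric ring opening of oxabenzonorbornadienes with carboxylates (trans-1,2 products), and the distal-attack regiochemistry of bridgehead-substituted oxabenzonorbornadienes; what is new is the desymmetrisation of a non-benzo-fused diene by arm selection.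

Step 5
Reactants: 6 trans-diene monobenzoate
Product: 7 [(3R,4S,5S,6R)-3-(benzoyloxy)-5,6-epoxy-4-hydroxycyclohex-1-en-1-yl]methyl benzoate
Conditions: VO(acac)2 (3 mol %), t-BuOOH (decane solution, 1.2 equiv), CH2Cl2, 0 °C
Reagents that add atoms: tert-butyl hydroperoxide, CC(C)(C)OO
Why: Vanadium-catalysed hydroxyl-directed epoxidation: the vanadate ester of the C4-OH delivers oxygen to the adjacent C5=C6 bond on its own face, which is also the face anti to the C3 benzoate, so C5 and C6 are set with the oxirane cis to 4-OH while the undirected, inductively deactivated C1=C2 bond is left alone.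

Step 6
Reactants: 7 syn-epoxy alcohol
Product: 8 [(3R,4R,5R,6S)-3-(benzoyloxy)-4,5,6-trihydroxycyclohex-1-en-1-yl]methyl benzoate (target)
Conditions: HClO4 (5 mol %), THF-H2O (3:1), 0 °C
Reagents that add atoms: water, O
Why: Acid-catalysed anti (SN2-type) hydrolysis of a vinyl epoxide: water should attack the allylically activated C6 rather than C5, which is deactivated by the flanking C4-OH, so C6 is inverted (OH trans to 5-OH), C5 keeps its oxygen cis to 4-OH, and the trans, cis, trans array of the target results.

## Compound list

1 | furfuryl alcohol | OCc1ccco1 | starting material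
2 | furfuryl benzoate | O=C(OCc1ccco1)c1ccccc1 | intermediate
3 | (Z)-1,2-bis(phenylsulfonyl)ethene | O=S(=O)(/C=C\S(=O)(=O)c1ccccc1)c1ccccc1 | starting material
4 | [2,3-cis-bis(phenylsulfonyl)-7-oxabicyclo[2.2.1]hept-5-en-1-yl]methyl benzoate (racemic; endo,endo isomer, one enantiomer drawn; the exo,exo isomer serves equally) | O=C(OC[C@]12O[C@H](C=C1)[C@H](S(=O)(=O)c3ccccc3)[C@@H]2S(=O)(=O)c4ccccc4)c5ccccc5 | intermediate
5 | (7-oxabicyclo[2.2.1]hepta-2,5-dien-1-yl)methyl benzoate (achiral) | O=C(OCC12C=CC(O1)C=C2)c1ccccc1 | intermediate
6 | [(3R,4R)-3-(benzoyloxy)-4-hydroxycyclohexa-1,5-dien-1-yl]methyl benzoate | O=C(OCC1=C[C@@H](OC(=O)c2ccccc2)[C@H](O)C=C1)c1ccccc1 | intermediate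
7 | [(3R,4S,5S,6R)-3-(benzoyloxy)-5,6-epoxy-4-hydroxycyclohex-1-en-1-yl]methyl benzoate (oxirane cis to 4-OH, trans to 3-OBz) | O=C(OCC1=C[C@@H](OC(=O)c2ccccc2)[C@H](O)[C@@H]3O[C@@H]31)c1ccccc1 | intermediate
8 | [(3R,4R,5R,6S)-3-(benzoyloxy)-4,5,6-trihydroxycyclohex-1-en-1-yl]methyl benzoate | O=C(OCC1=C[C@@H](OC(=O)c2ccccc2)[C@H](O)[C@H](O)[C@H]1O)c1ccccc1 | target

## Step count and risks

Total step count: 6. Longest linear sequence: 6.

**Step 4 (labelled step).**
- What may go wrong: the strained diene may isomerise at rhodium to phenolic material, both C=C bonds may chelate and sequester the metal, or the two enantiotopic arms may be discriminated poorly.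
- Fallback: it sets out from 5. One equivalent of mCPBA (NaHCO3, CH2Cl2, 0 °C) attacks either alkene from the exo face and should give racemic (5,6-exo-epoxy-7-oxabicyclo[2.2.1]hept-2-en-1-yl)methyl benzoate F1.
- F1 is an ordinary 7-oxanorbornene, the class for which Rh/Josiphos opening with heteroatom nucleophiles is established. Racemic bridgehead-substituted oxabicycles are known to undergo regiodivergent resolution with a cationic Rh/Josiphos catalyst.
- With benzoic acid, one enantiomer should give 7 directly. The other should give the separable tertiary alcohol [2-(benzoyloxy)-5,6-epoxy-1-hydroxycyclohex-3-en-1-yl]methyl benzoate F2.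
- The route is rejoined at 7 and step 5 is skipped, at the price of at most half of the material.

**Step 6.**
- What may go wrong: an allyl-cation pathway may erode regio- and stereocontrol (SN2' or syn attack), and the primary benzoate may participate and migrate.
- Fallback: it sets out from 7. The known neutral [Rh(CO)2Cl]2-catalysed alcoholysis of vinyl epoxides is anti and selective for the allylic carbon. With 4-methoxybenzyl alcohol (THF, rt) it should give the 6-O-(4-methoxybenzyl) ether of the target F3.
- Oxidative cleavage with DDQ (CH2Cl2, pH 7 buffer) then returns to the route at 8.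

**Step 3.**
- What may go wrong: the bridge alkoxide may be expelled instead of the second sulfinate, adventitious methoxide may cleave the benzoate, and the diene may decompose during isolation.
- Fallback: it sets out from 2 and unmasks the alkene oxidatively instead of reductively. Diels-Alder reaction with maleic anhydride (Et2O, rt) should give the racemic exo-anhydride adduct F4, and mild hydrolysis (THF-H2O, rt) the exo,exo-dicarboxylic acid F5.
- Anodic oxidative bis-decarboxylation (Pt, pyridine-H2O-Et3N, below 20 °C) then returns to the route at 5.

## Further compounds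

F1 | step 4 | (5,6-exo-epoxy-7-oxabicyclo[2.2.1]hept-2-en-1-yl)methyl benzoate (racemic; the enantiomer that leads to 7 is drawn) | O=C(OC[C@@]12O[C@@H](C=C1)[C@@H]3O[C@@H]32)c1ccccc1
F2 | step 4 | [2-(benzoyloxy)-5,6-epoxy-1-hydroxycyclohex-3-en-1-yl]methyl benzoate (1-OH trans to 2-OBz, oxirane cis to 1-OH; from the other enantiomer of F1) | O=C(OC[C@]1(O)[C@H](OC(=O)c2ccccc2)C=C[C@H]2O[C@H]21)c1ccccc1
F3 | step 6 | [(3R,4R,5S,6S)-3-(benzoyloxy)-4,5-dihydroxy-6-(4-methoxybenzyloxy)cyclohex-1-en-1-yl]methyl benzoate | O=C(OCC1=C[C@@H](OC(=O)c2ccccc2)[C@H](O)[C@H](O)[C@H]1OCc1ccc(OC)cc1)c1ccccc1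
F4 | step 3 | exo Diels-Alder adduct of furfuryl benzoate and maleic anhydride (racemic, one enantiomer drawn) | O=C(OC[C@]12O[C@H](C=C1)[C@H]3C(=O)OC(=O)[C@H]32)c1ccccc1
F5 | step 3 | 1-(benzoyloxymethyl)-7-oxabicyclo[2.2.1]hept-5-ene-2,3-exo,exo-dicarboxylic acid (racemic, one enantiomer drawn) | O=C(OC[C@]12O[C@H](C=C1)[C@@H](C(=O)O)[C@H]2C(=O)O)c1ccccc1
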